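The numbers were chosen freely.

Count what is left.

    first end groups + second end groups → links (k1 = 1.1 M⁻¹ s⁻¹)
    crystals ⇌ links, rate k2*(cs2 - [links]) while solid is left; crystals form when [links] > cs2 (cs2 = 1.3 mM, k2 = 1.0 s⁻¹)

all flasks: first end groups 0.10 M; second end groups 0.100 M
- winter: time 100 s
- dawn: time 200 s
- midnight: time 50 s

- for links the crystals are counted in
- as a solid, counted per litre of solution: crystals
- run time (winter): 100 s

1. which of these there is most of at the end, counted by the first end groups in it, winter (first end groups / links)
2. which of these there is most of at the end, counted by the first end groups in it, dawn (first end groups / links)
3. which of these there is most of at the end, counted by the first end groups in it, midnight (first end groups / links)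
4. how much there is at the end of the one of these that leads, in percent of the first end groups charged: winter
5. how much there is at the end of the one of these that leads, in percent of the first end groups charged: dawn
6. how much there is at the end of the one of these that leads, in percent of the first end groups charged: midnight

First and second end groups are charged alike, 0.10 M and 0.100 M, and they leave one for one. So a single fraction f, the part still unbound at time t, serves for both. The coupling then runs at its constant times the square of what is left, and the reciprocal of f starts at one and climbs in a straight line. It gains one in every τ, the time in which f falls to one half (the half-life of this second-order step at this charge): one over the constant times the charge, 9.09 s. Hence f = τ/(τ + t). Crystals stand nowhere in the coupling's rate and are counted with the links, so links are what f does not hold.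

My small table has one row per flask and two columns, t/τ and f. Midnight reads 5.50 and 15.4 %, winter 11.0 and 8.33 %, dawn 22.0 and 4.35 %. Even the shortest time, midnight's, stands past τ, so f is under one half in each row and links lead, with 84.6 % at midnight, 91.7 % in winter and 95.7 % at dawn.

Reading down the columns, each row has twice the time of the one before. From winter to dawn f falls to about half. Yet the gain in links shrinks: it is 7.1 percentage points from midnight to winter, and from winter to dawn it is less than that, 4 points.

The forecast names links for winter, links for dawn and links for midnight, at 91.7 %, 95.7 % and 84.6 %, holding that crystallisation “moves material only between forms of links”.

The flasks give links at 91.7 % in winter, links at 95.7 % at dawn and links at 84.6 % at midnight. Midnight's links have moved by 6 points with second end groups at 0.0890 M below or 0.115 M above the charge. Midnight read later, at 2.0 min, stands at 13.2 on the t/τ column, so f = 7.04 %, and that flask holds 7.04 % of its first end groups unbound.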